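The numbers stand for no real mixture; the run is a simulation.

Ochre and its neighbours differ in the charge of partner A, and you want to know which of them ends richest in target.

| setting | ochre | teal | red | green | amber |
|---|---|---|---|---|---|
| starting material | 0.013 M | 0.013 M | 0.013 M | 0.013 M | 0.013 M |
| partner A | 0.00150 M | 0.00500 M | 0.0150 M | 0.0400 M | 0.120 M |
| partner B | 0.0137 M | 0.0137 M | 0.0137 M | 0.0137 M | 0.0137 M |
| protic impurity | 0.0130 M | 0.0130 M | 0.0130 M | 0.0130 M | 0.0130 M |
| time | 5.0 h | 5.0 h | 5.0 h | 5.0 h | 5.0 h |

    starting material + partner B → open intermediate (k1 = 0.92 M⁻¹ min⁻¹)
    partner B + partner A → second intermediate (k2 = 0.18 M⁻¹ min⁻¹)
    open intermediate + second intermediate → target (k3 = 3.5 M⁻¹ min⁻¹)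
    2 second intermediate → homo product (k4 = 1.7 M⁻¹ min⁻¹)
    starting material + protic impurity → quenched substrate (k5 = 0.081 M⁻¹ min⁻¹)

* amount of target at the end, in percent of the starting material charged for ochre, teal, red, green, amber, in this order
* the course of these numbers from the first flask to the last (hardly changes / falls, then rises / rises all the way / rises, then falls / falls all the way)

- for a step with 2 of a species take k times the square, and two of it per event
- "hardly changes" means that all values lie within two and a half points (for a concentration: within two and a half percent of the largest)
- run time (ochre): 5.0 h

Partner B feeds both arms, so write its balance. Each turn of the opening step (starting material + partner B) makes one open intermediate, each turn of the activating step (partner B + partner A) makes one second intermediate, and the coupling of those two makes one target. Each target therefore costs two partner B, so your 0.0137 M pays for 0.00685 M of target, or 52.7 % of the starting material.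

Now climb the ladder in ochre, fastest rung first. Taking open intermediate at the starting material's charge, the coupling gives second intermediate a half-life of 15.2 min. The opening step halves starting material in 0.92 h, slower than the coupling. By the quench alone, with protic impurity at its charge, starting material has a half-life of 11.0 h, longer than the 5.0 h run. The activating step takes 43 h to halve partner B, slower than both the quench and the opening step, so ochre should hold plenty of open intermediate and little target.

The activating step speeds up as partner A is raised. So carry the split s, a selectivity factor for partner B: the activating rate over the opening rate, which is 0.602 at the start of green. It is 0.0226 in ochre and 1.81 in amber, and it reaches one at an even charge of 0.0664 M of partner A. Each target takes one open intermediate and one second intermediate, so target stands at or below the smaller arm, counted as what each step has made. Shared out at its start split, partner B gives green a second arm of 39.6 % of the starting material and amber an open arm of 37.6 %. My reckoning stops at these two estimates, which are not bounds, and they point to a rise and then a fall.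

The forecast starts from the same place, “Partner B is the shared reagent”, and gives 3.1 %, 9.5 %, 21.5 %, 33 % and 28 %, a course that rises, then falls. Its target values for green and amber stand below my estimated arms.

The simulation gives 3.02 %, 9.20 %, 21.4 %, 32.0 % and 26.8 %, a course that rises, then falls. In green, the split of what was made by the end, second intermediate formed over target plus open intermediate, reads 0.876 against 0.602 at the start, while in amber it reads 2.19 against 1.81. The row turns at 0.051 M of partner A, less than the even charge of 0.0664 M.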